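**Numbering used throughout.** 1 hexa-1,5-diyne; 2 diisobutylaluminium hydride; 3 bis-alane; 4 3-methylbut-3-en-1-ol; 5 its triflate; 6 3-methylcyclohex-2-enone; 7 bis(aluminium enolate); 8 dilithium enolate; 9 bis-ketone tetraene; 10 bis-decalone (C5/C5′ mixture); 11 trans,trans-bis-decalone; 12 target. Each half of the skeleton is numbered as a drimane, the second half primed.

## Analysis of the target

Compound 12 is a C30H50 hydrocarbon built from two identical bicyclic C15 halves joined by the C11–C11′ bond. In each half ring A is C1–C5 with C10, ring B is C5–C10, C4 carries two methyl groups, C10 the methyl C15, C8 the methyl C12 and C9 the linking methylene C11. Each half is a trans-fused octalin with a tetrasubstituted C8=C9 alkene and two stereocentres: C5 (S, tertiary, its hydrogen anti to C15) and C10 (S, quaternary). The halves are homochiral, so the molecule has a C2 axis through the midpoint of C11–C11′ and only two independent stereocentres; a wrong sense in one half gives the meso diastereomer, not the enantiomer. There is no heteroatom, and the only reactive sites are the two tetrasubstituted alkenes, which tolerate base but can migrate or trigger a methyl shift from C10 under strong acid. The difficulty lies in the quaternary C10 next to a fully substituted alkene carbon, the neighbouring quaternary C4, the hindered C8=C9 bonds, and the absence of any functional group, so that every handle must be temporary. The strategy rests on one observation: C10 carries a methyl group and the sp2 carbon C9 and lies two bonds from C4, so with C4 held as a carbonyl, C10 is the β-carbon and C5 the α-carbon of enone 6. The chain C9–C11–C11′–C9′ is then the inner four carbons of diyne 1, whose terminal carbons become methylene groups that are expelled when ring B closes.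

## Retrosynthetic reasoning

**12 to 11.** The four C4–CH3 bonds are cut, turning C4 and C4′ into ketones. The geminal dimethyl group carries no stereochemistry, so it can be installed last. A carbonyl at C4 is the one temporary group that makes C5 acidic and C10 electrophilic in the same ring. The forward reaction has to exchange C=O for C(CH3)2 in one operation by double methyl transfer, without disturbing C5 or the alkenes.

**11 to 10.** No bond is cut; only the configuration at C5 and C5′ is released. This lets the earlier C–C bond formation at C5 proceed without stereocontrol. The forward reaction is a base equilibration α to the C4 ketone, which should settle on the trans ring fusion.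

**10 to 9.** The C8=C9 double bonds are cut in the metathesis sense, each opening into two 1,1-disubstituted alkenes. Ring B has no other functional group, and this cut splits it into a four-carbon arm on C5 (C6, C7, C8 with C12) and C9 with an exocyclic methylene on C10. The forward reaction must close two six-membered rings to tetrasubstituted alkenes beside quaternary carbons, losing the methylene carbons as a volatile alkene.

**9 to 3, 5 and 6.** The bonds C9–C10, C9′–C10′, C5–C6 and C5′–C6′ are cut. C10 becomes the β-carbon of two molecules of 6, C9 and C9′ the nucleophilic carbons of bis-alane 3, C5 an enolate carbon and C6 the electrophilic carbon of two molecules of triflate 5. The two bonds per half sit on the α- and β-positions of one enone, so a single conjugate addition creates the quaternary stereocentre and delivers a regiodefined enolate for the second bond. Because the halves are identical, one catalyst-controlled event used twice sets both C10 centres. The forward reaction needs enantioselective 1,4-addition of a hindered alkenyl group at both ends of 3, followed by C-alkylation of the enolates at C5.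

**3 to 1 and 2; 5 to 4.** The two C–Al bonds of 3 are cut back to the alkyne carbons of 1 and the hydride 2; the forward hydroalumination must place aluminium on the internal carbons. Triflate 5 comes from alcohol 4 by sulfonylation. Both precursors are one step from commercial materials, so the risk of the route sits in the coupling that makes 9.

## Alternatives that were turned down

Alternative 1: A formyl group is added to C6 and C6′, and C5–C10 and C6–C7 are cut in both halves. Everything then derives from the acyclic bis-trienal A2, in which a diene C7=C8–C9=C10 is tethered through C1–C4 to an (E)-enal C5=C6–CHO. In the forward step a chiral imidazolidinone ammonium salt turns both aldehydes into iminium ions, which add intramolecularly to their dienes to give dialdehyde A1 with rings A, B, A′ and B′ closed at once. The formyl carbons are then removed by decarbonylation.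
- For: one step creates four rings, both quaternary C10 centres, both C5 centres with the trans fusion fixed by the transition-state geometry, and both tetrasubstituted alkenes. The gem-dimethyl groups are present from the start. On these points it is stronger than the chosen route, which needs a hard metathesis, an equilibration and a late C4 exchange.
- Against: the diene terminus C10 is fully substituted, so one carbon substituent must point inward in the s-cis conformer, which strongly retards cycloaddition. The iminium β-carbon C5 is neopentyl, next to quaternary C4, and the new C5–C10 bond makes three contiguous congested carbons under a mild organocatalyst developed for unhindered trienals. A2 needs two stereodefined tetrasubstituted C9=C10 alkenes and a long preparation, and two carbons are installed only to be excised.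
- Comparison: the chosen route reaches its key substrate in one step per component and places its risk in reaction classes that are well established for hindered substrates.

Alternative 2: C1–C10 and C1′–C10′ are cut, starting from ring B as the linked bis-enone A4, a 2,4-dimethylcyclohex-2-enone joined at C9. γ-Deprotonation at C8 and C8′ under chiral phase-transfer catalysis gives dienolates that add through C10 to methyl vinyl ketone A5, giving adduct A3 with both alkenes shifted to C8=C9.
- For: the tetrasubstituted alkenes arise by deconjugation without metathesis, the reagents are cheap and metal-free, and quaternary C10 blocks reconjugation. On the alkene it is stronger than the chosen route.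
- Against: hydroxide deprotonation of an unactivated enone at the γ-position is unfavourable, and ion-pair control over a dienolate lacking a second binding group is weak. α versus γ and C versus O attack compete, A5 oligomerises under base, and everything must succeed twice.
- After A3, ring A still has to be closed by aldol condensation, C4 dimethylated, C3 deoxygenated and C5 set by reducing a C5=C6 alkene beside a tetrasubstituted one. That is at least four further operations on both halves, with C5 dependent on facial selectivity.
- Comparison: the chosen route sets C10 with a catalyst class designed for quaternary centres on cyclic enones and needs three steps afterwards.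

Alternative 3: C1–C10 and C4–C5 are cut in both halves. Rings A and A′ come from cycloaddition of diene A8, 2-(triisopropylsilyloxy)buta-1,3-diene, to the two E-configured α-methyl enone units (C5=C10) of the acyclic tetraketone A7 under a chiral oxazaborolidinium Lewis acid, giving adduct A6.
- For: C5 and C10 are set together, their relation fixed by suprafacial addition to an E-alkene, so the trans fusion does not depend on equilibration, and the substrate is a simple symmetric chain. On C5 control it is stronger than the chosen route.
- Against: A7 has four ketone carbonyls and the Lewis acid must select the enone carbonyls C9 and C9′ over the methyl ketones at C8. The 1,4-dicarbonyl unit C9–C11–C11′–C9′ invites acid-mediated cyclodehydration, and α-methyl-β-alkyl acyclic enones are sluggish dienophiles.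
- After A6, ring B must be closed by reductive coupling of two carbonyl carbons (C8 and C9), the C3 oxygen removed, and the gem-dimethyl group placed on C4. The enol ether in A6 is C2=C3, and 3-ketones of trans-decalins enolise toward C2, so there is no direct way to C4.
- Comparison: the chosen route has oxygen only at C4, exactly where the gem-dimethyl group must go, and is several steps shorter.

Key step: step 3

**Assumptions.**
- Diyne 1 is bought as its stabilised pentane solution and used as such.
- L denotes the imidazolinium sulfonate trans-1-(2,6-diethylphenyl)-4,5-diphenyl-3-(2-sulfonatophenyl)-4,5-dihydro-1H-imidazol-3-ium inner salt, made separately and converted into its silver carbene with Ag2O. The enantiomer used is the one that delivers the alkenyl group to the Si face of C3 of 6.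
- Compound 9 is written as the isomer with C6 anti to C9. Epimers at C5 or C5′ are not separated and converge in step 5.
- Enolate 8 is written as a simple lithium enolate, although it may stay associated with the alane set free from 7.

## Route

Step 1
Reactants: 1 hexa-1,5-diyne; 2 diisobutylaluminium hydride (2.05 equiv)
Product: 3 hexa-1,5-diene-2,5-diylbis(diisobutylalane)
Conditions: Ni(dppp)Cl2 (6 mol%), THF, 0 → 22 °C, 2 h; solution used directly in step 3
Reagents that add atoms: none
Why: Nickel-catalysed α-selective hydroalumination of a terminal alkyl alkyne: the bisphosphine nickel hydride adds across each C≡C bond with the metal on the internal carbon, and exchange with Al–H leaves aluminium on the future C9 and C9′. The two alkynes are separated by two CH2 groups and react independently; the hydride excess is kept small so that little Al–H remains to reduce 6 later.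

Step 2
Reactants: 4 3-methylbut-3-en-1-ol
Product: 5 3-methylbut-3-en-1-yl trifluoromethanesulfonate
Conditions: Tf2O, 2,6-di-tert-butyl-4-methylpyridine, CH2Cl2, −78 °C; cold pentane/silica filtration; used at once
Reagents that add atoms: trifluoromethanesulfonic anhydride, O=S(=O)(OS(=O)(=O)C(F)(F)F)C(F)(F)F
Why: O-Sulfonylation of a primary alcohol. The hindered base cannot be N-alkylated by the product, and low temperature with immediate use suppresses ionisation assisted by the 1,1-disubstituted alkene.

Step 3
Reactants: 3 hexa-1,5-diene-2,5-diylbis(diisobutylalane) (1.0 equiv); 6 3-methylcyclohex-2-en-1-one (2.1 equiv); 5 3-methylbut-3-en-1-yl trifluoromethanesulfonate (3 equiv)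
Product: 9 3,3′-(hexa-1,5-diene-2,5-diyl)bis[(2R,3S)-3-methyl-2-(3-methylbut-3-en-1-yl)cyclohexan-1-one], via bis(diisobutylaluminium) enolate 7 (not isolated), via dilithium enolate 8 (not isolated)
Conditions: Cu(OTf)2 (10 mol%), silver carbene from Ag2O and L (5 mol%), THF, −30 → 22 °C; then MeLi (2.5 equiv), −78 → 0 °C; then 5, THF, −78 → −20 °C; aq. potassium sodium tartrate
Reagents that add atoms: none
Why: The alane reduces Cu(OTf)2 to monovalent copper and Al-to-Cu exchange gives an alkenylcopper carbene complex whose sulfonate arm holds the aluminium that activates the enone carbonyl; π-complexation, oxidative addition at C10 to a trivalent copper enolate and reductive elimination form C9–C10 and release the aluminium enolate, and the cycle repeats at the second C–Al bond to give 7. This is the copper-catalysed enantioselective conjugate addition of α-alkenylalanes to β-substituted cyclic enones with alkylation of the resulting enolate, a tandem conjugate addition–enolate alkylation, run here in both directions. No ring is closed in this step. C10 and C10′ are set by the chiral carbene ligand, which must expose the Si face of C3 of 6; since two independent additions are needed, most minor-sense events end in the separable meso-type diastereomer, so the C2-symmetric product should be enriched in one enantiomer. MeLi converts each O–Al bond into the lithium enolate 8, whose double bond is fixed between C4 and C5 by the conjugate addition, so SN2 attack on 5 can only form C5–C6 and C5′–C6′. The chain should enter mainly anti to the larger alkenyl group on C10, but C5 is not relied on here because step 5 corrects it. The step needs 1,4- over 1,2-addition and alkenyl over isobutyl transfer, secured by the copper carbene and the sp2 C–Al bond, and C- over O-alkylation, favoured by the lithium counter-ion in THF at low temperature without a dipolar cosolvent, which would promote O-alkylation and be alkylated by the triflate itself.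

Step 4
Reactants: 9 3,3′-(hexa-1,5-diene-2,5-diyl)bis[(2R,3S)-3-methyl-2-(3-methylbut-3-en-1-yl)cyclohexan-1-one] (with its C5 epimers)
Product: 10 5,5′-(ethane-1,2-diyl)bis[(4aS)-4a,6-dimethyl-3,4,4a,7,8,8a-hexahydronaphthalen-1(2H)-one], carried as the mixture of epimers at C8a and C8a′ (drimane C5 and C5′)
Conditions: RuCl2[1,3-bis(2-methylphenyl)imidazolidin-2-ylidene](=CH-C6H4-2-O-i-Pr) (2 × 10 mol%), toluene (0.005 M), 80 °C, argon sparge
Reagents that add atoms: none
Why: Double ring-closing olefin metathesis with a ruthenium carbene whose small N-aryl groups admit 1,1-disubstituted alkenes; the catalyst should load on the less hindered isopropenyl group and close onto C9=CH2, giving the six-membered ring B with the tetrasubstituted C8=C9 bond. The quaternary C10 holds the two alkenes close and ethene loss drives the reaction; the competing closures (C9 with C9′ to a cyclobutene, or across the halves to a nine-membered ring) are strained.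

Step 5
Reactants: 10 bis-decalone as the C5/C5′ epimer mixture
Product: 11 5,5′-(ethane-1,2-diyl)bis[(4aS,8aR)-4a,6-dimethyl-3,4,4a,7,8,8a-hexahydronaphthalen-1(2H)-one] (both halves trans-fused)
Conditions: NaOMe, MeOH/THF, 22 → 50 °C
Reagents that add atoms: none
Why: Base-mediated epimerisation α to a ketone through the C4–C5 enolate under thermodynamic control. The trans-fused decalone should be favoured because C6 and C9 are both equatorial on ring A and, with C4 and C8 sp2, the axial C15 methyl has only two syn-axial hydrogens; C10 bears no hydrogen and cannot epimerise.

Step 6
Reactants: 11 trans,trans-bis-decalone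
Product: 12 1,2-bis[(4aS,8aS)-2,5,5,8a-tetramethyl-3,4,4a,5,6,7,8,8a-octahydronaphthalen-1-yl]ethane (target, CNP0372467.1)
Conditions: Me2TiCl2 (5 equiv; made in the flask from Me2Zn and TiCl4, 5 equiv each), CH2Cl2, −40 → 0 °C
Reagents that add atoms: dimethylzinc, C[Zn]C; dimethyltitanium dichloride, C[Ti](C)(Cl)Cl
Why: Geminal dimethylation of a ketone with Me2TiCl2, which forms when dimethylzinc hands its methyl groups to TiCl4: a methyl group adds to the carbonyl, the titanium alkoxide ionises to the tertiary C4 cation, and a second methyl group is delivered from titanium. C5 and C10 are untouched provided the cation is trapped faster than it eliminates or shifts, and the tetrasubstituted alkenes should be inert to the reagent at low temperature in the absence of protic acid.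

## Compound list

1 | hexa-1,5-diyne | C#CCCC#C | starting material
2 | diisobutylaluminium hydride | CC(C)C[AlH]CC(C)C | starting material
3 | hexa-1,5-diene-2,5-diylbis(diisobutylalane) | C=C(CCC(=C)[Al](CC(C)C)CC(C)C)[Al](CC(C)C)CC(C)C | intermediate
4 | 3-methylbut-3-en-1-ol | C=C(C)CCO | starting material
5 | 3-methylbut-3-en-1-yl trifluoromethanesulfonate | C=C(C)CCOS(=O)(=O)C(F)(F)F | intermediate
6 | 3-methylcyclohex-2-en-1-one | CC1=CC(=O)CCC1 | starting material
7 | 2,5-bis[(1S)-3-(diisobutylalumanyloxy)-1-methylcyclohex-2-en-1-yl]hexa-1,5-diene | C=C(CCC(=C)[C@@]1(C)CCCC(O[Al](CC(C)C)CC(C)C)=C1)[C@@]1(C)CCCC(O[Al](CC(C)C)CC(C)C)=C1 | intermediate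
8 | 2,5-bis[(1S)-3-(lithiooxy)-1-methylcyclohex-2-en-1-yl]hexa-1,5-diene | C=C(CCC(=C)[C@@]1(C)CCCC(O[Li])=C1)[C@@]1(C)CCCC(O[Li])=C1 | intermediate
9 | 3,3′-(hexa-1,5-diene-2,5-diyl)bis[(2R,3S)-3-methyl-2-(3-methylbut-3-en-1-yl)cyclohexan-1-one] | C=C(C)CC[C@H]1C(=O)CCC[C@]1(C)C(=C)CCC(=C)[C@@]1(C)CCCC(=O)[C@@H]1CCC(C)=C | intermediate
10 | 5,5′-(ethane-1,2-diyl)bis[(4aS)-4a,6-dimethyl-3,4,4a,7,8,8a-hexahydronaphthalen-1(2H)-one], epimer mixture at C8a/C8a′ (written with these centres undefined) | CC1=C(CCC2=C(C)CCC3C(=O)CCC[C@]23C)[C@@]2(C)CCCC(=O)C2CC1 | intermediate
11 | 5,5′-(ethane-1,2-diyl)bis[(4aS,8aR)-4a,6-dimethyl-3,4,4a,7,8,8a-hexahydronaphthalen-1(2H)-one] | CC1=C(CCC2=C(C)CC[C@H]3C(=O)CCC[C@]23C)[C@@]2(C)CCCC(=O)[C@@H]2CC1 | intermediate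
12 | 1,2-bis[(4aS,8aS)-2,5,5,8a-tetramethyl-3,4,4a,5,6,7,8,8a-octahydronaphthalen-1-yl]ethane | CC1=C(CCC2=C(C)CC[C@H]3C(C)(C)CCC[C@]23C)[C@@]2(C)CCCC(C)(C)[C@@H]2CC1 | target

## Step count and risk

Total step count: 6. Longest linear sequence: 5 steps (1, 3, 4, 5, 6); step 2 is a one-step branch.

**Step 3 (key step).** The most likely failures are incomplete transfer at the second C–Al bond, which would leave mono-adducts, and loss of the enolate during alkylation. The enolate can be lost by proton exchange with product, by E2 elimination of the homoallylic triflate, or by O-alkylation, because the C5 enolate is hindered by the neighbouring quaternary C10 and aluminium residues are present. The fallback separates the two bond formations. It sets out from 3 and 6: the conjugate addition is run as before, but enolate 7 is silylated with Me3SiOTf to the bis(trimethylsilyl enol ether) F1, which is isolated and freed from excess 6 and mono-adducts. MeLi in THF then regenerates the aluminium-free dilithium enolate 8, which is alkylated in THF/HMPA with 4-iodo-2-methylbut-1-ene F2, made from 4 with PPh3, I2 and imidazole. The sequence returns to the route at 9.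

**Step 4.** Ring closure may stall after the catalyst has loaded on the isopropenyl group, since the second alkene is 1,1-disubstituted and sits on a quaternary carbon; slow turnover then gives way to catalyst decay or to dimerisation through the isopropenyl ends. The fallback forms C8=C9 by reductive carbonyl coupling instead of metathesis. It sets out from 9: both C4 ketones are protected with 1,2-bis(trimethylsilyloxy)ethane and catalytic Me3SiOTf to give the bis(ethylene ketal) F3. Ozonolysis with Me2S work-up cleaves all four methylene groups to the tetraketone F4. A McMurry coupling (TiCl3(DME)1.5, Zn–Cu, DME, reflux, slow addition) joins C8 to C9 in each half to give the bis-ketal F5. Mild aqueous acid removes the ketals and the material returns at 10.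

**Step 5.** Enolisation toward the hindered C5 may be slow compared with the C3 side, and the equilibrium may not lie far enough on the trans side, leaving cis-fused material that cannot be corrected after step 6. The fallback sets C5 kinetically. It sets out from 10: Me3SiCl, NaI and Et3N in MeCN give the more substituted bis(trimethylsilyl enol ether) F6 with the double bonds at C4=C5. MeLi converts it into the dilithium enolate F7, and protonation at −78 °C with a hindered phenol should deliver hydrogen to C5 from the face opposite the axial C15 methyl. This gives the trans fusion and returns at 11.

**Step 6.** The C4 cation may lose a proton to an alkene or accept hydride from C5 before the second methyl arrives, and adventitious acid could move the C8=C9 bond or trigger a methyl shift from C10. The fallback avoids a cation at C4. It sets out from 11: Wittig methylenation with Ph3P=CH2 gives the bis(4-methylene) compound F8. Cyclopropanation with Et2Zn and CH2I2 should take the exposed exocyclic alkenes in preference to the shielded tetrasubstituted ones and give the bis(spirocyclopropane) F9. Hydrogenolysis (H2, PtO2, AcOH) opens each cyclopropane at its CH2–CH2 bond to the gem-dimethyl group and returns at 12.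

## Further compounds

F1 | step 3 | 2,5-bis[(1S)-1-methyl-3-(trimethylsilyloxy)cyclohex-2-en-1-yl]hexa-1,5-diene | C=C(CCC(=C)[C@@]1(C)CCCC(O[Si](C)(C)C)=C1)[C@@]1(C)CCCC(O[Si](C)(C)C)=C1
F2 | step 3 | 4-iodo-2-methylbut-1-ene | C=C(C)CCI
F3 | step 4 | bis(ethylene ketal) of 9 at C4 and C4′ | C=C(C)CC[C@H]1C2(OCCO2)CCC[C@]1(C)C(=C)CCC(=C)[C@@]1(C)CCCC2(OCCO2)[C@@H]1CCC(C)=C
F4 | step 4 | tetraketone bis(ethylene ketal) with ketones at C8, C9, C9′ and C8′ | CC(=O)CC[C@H]1C2(OCCO2)CCC[C@]1(C)C(=O)CCC(=O)[C@@]1(C)CCCC2(OCCO2)[C@@H]1CCC(C)=O
F5 | step 4 | bis(ethylene ketal) of 10 at C4 and C4′ | CC1=C(CCC2=C(C)CC[C@H]3C4(OCCO4)CCC[C@]23C)[C@@]2(C)CCCC3(OCCO3)[C@@H]2CC1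
F6 | step 5 | bis(trimethylsilyl enol ether) of 10 with C4=C5 and C4′=C5′ double bonds | CC1=C(CCC2=C(C)CCC3=C(O[Si](C)(C)C)CCC[C@]23C)[C@@]2(C)CCCC(O[Si](C)(C)C)=C2CC1
F7 | step 5 | dilithium C4=C5 enolate of 10 | CC1=C(CCC2=C(C)CCC3=C(O[Li])CCC[C@]23C)[C@@]2(C)CCCC(O[Li])=C2CC1
F8 | step 6 | bis(4-methylene) analogue of 11 | CC1=C(CCC2=C(C)CC[C@H]3C(=C)CCC[C@]23C)[C@@]2(C)CCCC(=C)[C@@H]2CC1
F9 | step 6 | bis(spirocyclopropane) at C4 and C4′ | CC1=C(CCC2=C(C)CC[C@H]3C4(CC4)CCC[C@]23C)[C@@]2(C)CCCC3(CC3)[C@@H]2CC1
A1 | alternative 1 | 6,6′-diformyl derivative of 12 | CC1=C(CCC2=C(C)C[C@H](C=O)[C@H]3C(C)(C)CCC[C@]23C)[C@@]2(C)CCCC(C)(C)[C@@H]2[C@@H](C=O)C1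
A2 | alternative 1 | C2-symmetric bis-trienal with (E)-enals, C9=C10 geometry left open | O=C/C=C/C(C)(C)CCCC(C)=C(CCC(=C(C)CCCC(C)(C)/C=C/C=O)C(C)=C)C(C)=C
A3 | alternative 2 | bis-Michael adduct with quaternary C10 and C10′ and C8=C9 alkenes | CC1=C(CCC2=C(C)CCC(=O)[C@]2(C)CCC(C)=O)[C@@](C)(CCC(C)=O)C(=O)CC1
A4 | alternative 2 | 3,3′-(ethane-1,2-diyl)bis(2,4-dimethylcyclohex-2-en-1-one) | CC1CCC(=O)C(C)=C1CCC1=C(C)C(=O)CCC1C
A5 | alternative 2 | but-3-en-2-one (methyl vinyl ketone) | C=CC(C)=O
A6 | alternative 3 | bis(cyclohexene triisopropylsilyl enol ether) Diels–Alder adduct | CC(=O)CC[C@H]1CC(O[Si](C(C)C)(C(C)C)C(C)C)=CC[C@]1(C)C(=O)CCC(=O)[C@@]1(C)CC=C(O[Si](C(C)C)(C(C)C)C(C)C)C[C@@H]1CCC(C)=O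
A7 | alternative 3 | (5E,11E)-6,11-dimethylhexadeca-5,11-diene-2,7,10,15-tetraone | CC(=O)CC/C=C(\C)C(=O)CCC(=O)/C(C)=C/CCC(C)=O
A8 | alternative 3 | 2-(triisopropylsilyloxy)buta-1,3-diene | C=CC(=C)O[Si](C(C)C)(C(C)C)C(C)C
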